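**Retrosynthetic overview**

1. Target 11 comes from mono-O-methylation of the locally symmetric dibromoresorcinol 10, which comes from twofold bromination (C3', C5') of the 2-aryloxyresorcinol 9.
2. 9 comes from a double Baeyer–Villiger oxidation and methanolysis of the 2-aryloxyisophthalaldehyde 6. The feature used is that ring-B C1' (the ether carbon) is flanked by two oxygenated carbons, C2' (OH) and C6' (OMe), and both oxygens are delivered from formyl groups.
3. 6 comes from SNAr formation of the C1'–O bond between phenol 4 and 2-fluoroisophthalaldehyde 5; the same two formyl groups activate C1'.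
4. 4 comes from O-methylation and then Baeyer–Villiger oxidation of 3,5-dibromosalicylaldehyde 1.
5. No ring is formed at any stage: ring A is bought as 1 and ring B as 5.

Key step: step 4

Remark: the target has no stereocentre and the diaryl ether axis is not configurationally stable, so the compound is achiral and no stereocontrol is needed. Reagents such as MeI, mCPBA and NBS are named under the steps and are not numbered.

**Route**

Step 1
Reactants: 1 3,5-dibromosalicylaldehyde
Product: 2 3,5-dibromo-2-methoxybenzaldehyde
Conditions: MeI (1.5 equiv), K2CO3 (2 equiv), DMF, rt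
Reagents that add atoms: methyl iodide, CI
Why: Williamson O-methylation (SN2 of the acidic phenoxide on MeI) is routine for ortho-substituted salicylaldehydes in DMF, and capping the phenol ensures that the later peracid oxidation gives a monophenol by the Baeyer–Villiger formate pathway.

Step 2
Reactants: 2 3,5-dibromo-2-methoxybenzaldehyde
Product: 4 3,5-dibromo-2-methoxyphenol, via aryl formate 3 (not isolated)
Conditions: mCPBA (1.5 equiv), CH2Cl2, rt to 40 °C; aq. Na2S2O3/NaHCO3 wash; then MeOH, Et3N (cat.), rt
Reagents that add atoms: mCPBA, OOC(=O)c1cccc(Cl)c1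
Why: Baeyer–Villiger (Dakin-type) oxidation, in which the ortho-methoxy group should favour aryl over hydride migration in the Criegee adduct to give formate 3, which mild methanolysis cleaves to the phenol while the aryl bromides and the methyl ether are inert to peracid.

Step 3
Reactants: 4 3,5-dibromo-2-methoxyphenol; 5 2-fluoroisophthalaldehyde
Product: 6 2-(3,5-dibromo-2-methoxyphenoxy)benzene-1,3-dicarbaldehyde
Conditions: K2CO3 (1.5 equiv), dry DMF, 60 °C
Reagents that add atoms: none
Why: Nucleophilic aromatic substitution by addition–elimination, in which two ortho formyl groups stabilise the Meisenheimer intermediate so that the weakly nucleophilic phenoxide of 4 should displace fluoride under mild carbonate conditions, while the unactivated C–Br bonds of ring A stay intact.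

Step 4
Reactants: 6 2-(3,5-dibromo-2-methoxyphenoxy)benzene-1,3-dicarbaldehyde
Product: 9 2-(3,5-dibromo-2-methoxyphenoxy)benzene-1,3-diol, via mono-formate aldehyde 7 (not isolated), via bis-formate 8 (not isolated)
Conditions: mCPBA (3 equiv), CH2Cl2, 0 °C to reflux; aq. Na2S2O3/NaHCO3 wash; then MeOH, Et3N (cat.), rt
Reagents that add atoms: mCPBA, OOC(=O)c1cccc(Cl)c1
Why: The peracid adds to each formyl carbon to give a Criegee peroxyhemiacetal, from which the ring carbon migrates to oxygen with loss of 3-chlorobenzoate, turning first one and then the other Ar–CHO into Ar–OCHO (6 to 7 to 8), and amine-catalysed methanolysis then removes both formyl groups as methyl formate to release resorcinol 9. The closest known reaction is the Baeyer–Villiger (Dakin-type) oxidation of ortho-aryloxy- and ortho-alkoxybenzaldehydes to the corresponding phenols, here run twice on one ring. No ring is closed and no stereocentre is formed; the step creates the C2'–O and C6'–O bonds of ring B. The selectivity needed is aryl over hydride migration in both Criegee adducts, and it is secured by the ether oxygen at C1', which is ortho to both migrating carbons and stabilises the electron-deficient migrating terminus by lone-pair donation, whereas the second carbonyl substituent sits meta and acts only inductively. Ring A carries no oxidisable group, and ring B stays protected as the electron-poor bis-formate until the excess peracid has been destroyed by the thiosulfate wash, so the electron-rich diol should not meet oxidant. The two formyl groups thus serve twice, first as activators for the SNAr at C1' and then as the source of the two flanking oxygens.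

Step 5
Reactants: 9 2-(3,5-dibromo-2-methoxyphenoxy)benzene-1,3-diol
Product: 10 4,6-dibromo-2-(3,5-dibromo-2-methoxyphenoxy)benzene-1,3-diol
Conditions: NBS (2.05 equiv), MeCN, −10 °C to rt
Reagents that add atoms: N-bromosuccinimide, O=C1CCC(=O)N1Br
Why: Electrophilic aromatic bromination, in which C4 and C6 of the resorcinol (C3' and C5' of ring B) are each ortho to one hydroxyl and para to the other and should take the two bromines, while C5 is meta to both hydroxyls and ring A is deactivated by its two bromines.

Step 6
Reactants: 10 4,6-dibromo-2-(3,5-dibromo-2-methoxyphenoxy)benzene-1,3-diol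
Product: 11 4,6-dibromo-2-(3,5-dibromo-2-methoxyphenoxy)-3-methoxyphenol (target)
Conditions: K2CO3 (1.0 equiv), MeI (1.0 equiv), DMF, 0 °C to rt; unreacted 10 recovered by chromatography
Reagents that add atoms: methyl iodide, CI
Why: Williamson mono-O-methylation, in which the two hydroxyls of 10 are equivalent so that either gives 11, and one equivalent each of base and MeI should favour the mono-ether because the monoanion of the diol forms more readily than the anion of the product or the dianion, with the diol and the dimethyl ether separable by polarity.

**Compound list**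

1 | 3,5-dibromosalicylaldehyde | O=Cc1cc(Br)cc(Br)c1O | starting material
2 | 3,5-dibromo-2-methoxybenzaldehyde | COc1c(Br)cc(Br)cc1C=O | intermediate
3 | 3,5-dibromo-2-methoxyphenyl formate | COc1c(Br)cc(Br)cc1OC=O | intermediate (not isolated)
4 | 3,5-dibromo-2-methoxyphenol | COc1c(Br)cc(Br)cc1O | intermediate
5 | 2-fluoroisophthalaldehyde | O=Cc1cccc(C=O)c1F | starting material
6 | 2-(3,5-dibromo-2-methoxyphenoxy)benzene-1,3-dicarbaldehyde | COc1c(Br)cc(Br)cc1Oc1c(C=O)cccc1C=O | intermediate
7 | 2-(3,5-dibromo-2-methoxyphenoxy)-3-formylphenyl formate | COc1c(Br)cc(Br)cc1Oc1c(C=O)cccc1OC=O | intermediate (not isolated)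
8 | 2-(3,5-dibromo-2-methoxyphenoxy)-1,3-phenylene diformate | COc1c(Br)cc(Br)cc1Oc1c(OC=O)cccc1OC=O | intermediate (not isolated)
9 | 2-(3,5-dibromo-2-methoxyphenoxy)benzene-1,3-diol | COc1c(Br)cc(Br)cc1Oc1c(O)cccc1O | intermediate
10 | 4,6-dibromo-2-(3,5-dibromo-2-methoxyphenoxy)benzene-1,3-diol | COc1c(Br)cc(Br)cc1Oc1c(O)c(Br)cc(Br)c1O | intermediate
11 | 4,6-dibromo-2-(3,5-dibromo-2-methoxyphenoxy)-3-methoxyphenol | COc1c(Br)cc(Br)cc1Oc1c(O)c(Br)cc(Br)c1OC | target

**Step count**

Total steps: 6. Longest linear sequence: 6 steps (1 to 11); 5 enters at step 3.

**Steps most likely to fail**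

1. Step 4. Hydride migration may compete with aryl migration in one or both Criegee adducts, or the oxidation may stall after the first formyl group, so that carboxylic acids form in place of the formates. Fallback: the route leaves at 6 and replaces hydrogen by methyl as the competing migrating group. Addition of MeMgBr (2.2 equiv, THF, −78 to 0 °C) to both formyl groups should give 1,1'-[2-(3,5-dibromo-2-methoxyphenoxy)-1,3-phenylene]diethanol F1 as a mixture of diastereomers of no consequence. Dess–Martin oxidation in CH2Cl2 should give the diketone 1,1'-[2-(3,5-dibromo-2-methoxyphenoxy)-1,3-phenylene]diethanone F2. Baeyer–Villiger oxidation with trifluoroperacetic acid (trifluoroacetic anhydride, urea–H2O2, Na2HPO4, CH2Cl2), where aryl migrates far more readily than methyl, should give 2-(3,5-dibromo-2-methoxyphenoxy)-1,3-phenylene diacetate F3. Methanolysis with K2CO3 in MeOH comes back to the route at 9.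

2. Step 6. Alkylation may run on to the dimethyl ether or stop short, giving a near-statistical mixture of diol, mono-ether and di-ether, because the two hydroxyls are equivalent. Fallback: the route leaves at 4 and builds ring B with the two oxygens already different. SNAr of 4 on commercial 2-fluoro-3-methoxybenzaldehyde (COc1cccc(C=O)c1F; Cs2CO3, DMSO, 120 °C) should give 2-(3,5-dibromo-2-methoxyphenoxy)-3-methoxybenzaldehyde F4. A single Baeyer–Villiger oxidation with mCPBA in CH2Cl2 should give 2-(3,5-dibromo-2-methoxyphenoxy)-3-methoxyphenyl formate F5, which is not isolated and is cleaved with MeOH and catalytic Et3N to 2-(3,5-dibromo-2-methoxyphenoxy)-3-methoxyphenol F6. Bromination with NBS (2 equiv, MeCN, 0 °C) at the positions ortho and para to the free hydroxyl (para and ortho to the methoxy group) comes back to the route at the target 11.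

3. Step 3. Addition of the weakly nucleophilic, ortho-substituted phenoxide to the crowded C–F carbon may be slow, and the fluoro-dialdehyde may meanwhile be consumed by adventitious hydroxide, by dimethylamine from the solvent, or by aldehyde condensation. Fallback: the route leaves at 4 and uses smaller, base-stable activating groups. SNAr of 4 on commercial 2-fluoroisophthalonitrile (N#Cc1cccc(C#N)c1F; Cs2CO3, DMSO, 80–100 °C) should give 2-(3,5-dibromo-2-methoxyphenoxy)benzene-1,3-dicarbonitrile F7. Reduction with DIBAL-H (2.5 equiv, toluene/CH2Cl2, −78 to 0 °C) should give the bis-aldimine 1,1'-[2-(3,5-dibromo-2-methoxyphenoxy)-1,3-phenylene]dimethanimine F8, which is not isolated and is hydrolysed by the aqueous HCl work-up, coming back to the route at 6.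

**Further compounds**

F1 | step 4 | 1,1'-[2-(3,5-dibromo-2-methoxyphenoxy)-1,3-phenylene]diethanol | COc1c(Br)cc(Br)cc1Oc1c(C(C)O)cccc1C(C)O
F2 | step 4 | 1,1'-[2-(3,5-dibromo-2-methoxyphenoxy)-1,3-phenylene]diethanone | COc1c(Br)cc(Br)cc1Oc1c(C(C)=O)cccc1C(C)=O
F3 | step 4 | 2-(3,5-dibromo-2-methoxyphenoxy)-1,3-phenylene diacetate | COc1c(Br)cc(Br)cc1Oc1c(OC(C)=O)cccc1OC(C)=O
F4 | step 6 | 2-(3,5-dibromo-2-methoxyphenoxy)-3-methoxybenzaldehyde | COc1cccc(C=O)c1Oc1cc(Br)cc(Br)c1OC
F5 | step 6 | 2-(3,5-dibromo-2-methoxyphenoxy)-3-methoxyphenyl formate | COc1cccc(OC=O)c1Oc1cc(Br)cc(Br)c1OC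
F6 | step 6 | 2-(3,5-dibromo-2-methoxyphenoxy)-3-methoxyphenol | COc1cccc(O)c1Oc1cc(Br)cc(Br)c1OC
F7 | step 3 | 2-(3,5-dibromo-2-methoxyphenoxy)benzene-1,3-dicarbonitrile | COc1c(Br)cc(Br)cc1Oc1c(C#N)cccc1C#N
F8 | step 3 | 1,1'-[2-(3,5-dibromo-2-methoxyphenoxy)-1,3-phenylene]dimethanimine | COc1c(Br)cc(Br)cc1Oc1c(C=N)cccc1C=N
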